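Follow the partner.

common to all: substrate 25 mM; partner 15.0 mM; free catalyst 0.19 mM; time 2.0 h

|  | temperature |
|---|---|
| violet | 90 °C |
| grey | 110 °C |
| ochre | 70 °C |

    partner + free catalyst ⇌ catalyst intermediate A (K1 = 140 M⁻¹, k1 = 6500 M⁻¹ min⁻¹, Ea1 = 50.0 kJ mol⁻¹, ΔH1 = −76.0 kJ mol⁻¹)
    substrate + catalyst intermediate A ⇌ catalyst intermediate B (K2 = 25 M⁻¹, k2 = 1100 M⁻¹ min⁻¹, Ea2 = 36.0 kJ mol⁻¹, ΔH2 = −14.0 kJ mol⁻¹)
    catalyst intermediate B ⇌ catalyst intermediate C (K3 = 0.96, k3 = 27 min⁻¹, Ea3 = 87.0 kJ mol⁻¹, ΔH3 = −70.0 kJ mol⁻¹)
    catalyst intermediate C → by-product + catalyst intermediate D (k4 = 150 min⁻¹, Ea4 = 90.0 kJ mol⁻¹)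
    catalyst intermediate D → free catalyst + product (k5 = 71 min⁻¹, Ea5 = 93.0 kJ mol⁻¹)
    (constants at 70 °C)

- all constants are for 70 °C and move with temperature by the activation energies and enthalpies

1. the best flask by amount of product, in percent of the substrate charged; "all alike" if 1.5 percentage points covers them all (violet / grey / ochre / all alike)
2. amount of product at the end, in percent of the substrate charged, violet
3. amount of product at the end, in percent of the substrate charged, grey
4. amount of product at the end, in percent of the substrate charged, ochre

Each product uses one partner and one substrate, and the partner is charged at 15.0 mM, less than the 25 mM of substrate, so it is the limiting reagent. The ceiling, the partner charge over the substrate charge, is then 60.0 % of the substrate charged. You still have to ask whether 2.0 h is long enough to reach it.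

Take ochre, where the constants stand as printed. There, catalyst intermediate A either falls back to partner and free catalyst or takes up substrate, and what takes up substrate may still fall back from catalyst intermediate B. Replace the falling substrate by its mean and count the catalyst as free:

c(substrate), mean: 17.5 mM

catalyst intermediate A takes up substrate at: 19.3 min⁻¹

catalyst intermediate A falls back at: 46.4 min⁻¹

catalyst intermediate B goes forward at: 22.7 min⁻¹

catalyst intermediate B falls back at: 44.0 min⁻¹

share of catalyst intermediate B that goes on: 34.1 %

share of catalyst intermediate A that goes on: 12.4 %

mean life of the partner, pseudo-first-order: 6.54 min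

The weak link in ochre is the mean, because the last partner meets substrate at its end level, 10.0 mM, lower than the mean. Reforged with that level:

catalyst intermediate A takes up substrate at: 11.0 min⁻¹

share of catalyst intermediate A that goes on: 7.47 %

mean life of the partner: 10.8 min

The mean made the partner's life shorter by a factor of 1.65, yet 120 min still holds 11.1 of the reforged mean lives, far more than one. So I commit to 60.0 % for ochre. Heat lowers the binding of substrate, whose constant goes from 25.0 M⁻¹ in ochre to 15.0 M⁻¹ in grey, and I have no figure for what that costs. I therefore keep the same number, with less confidence, as 60.0 % for violet and 60.0 % for grey.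

The forecast gave 59.9 % for violet, 59.2 % for grey, 60 % for ochre, and all alike, saying: “Heating speeds every step but weakens the exothermic binding equilibria”. Its grey number stands below mine.

The flasks give 60.0 % for violet, 59.2 % for grey and 60.0 % for ochre, which is all alike.

Violet's slowest mode has a half-life of 0.205 h at 2.00 h, the run is ten times that long, and 0.067 % of its partner is left unbound. Grey at the same time still has 1.4 % of its partner unbound and stands 0.80 percentage points under the ceiling, against a margin of 1.5 points, and after 20.0 h it reads 60.0 %. In a further flask like violet but with 42 mM of substrate, the ceiling is 35.7 %, and that flask ends with partner at 0 % of its charge and product at 35.7 %.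

All constants were set for the occasion; what happens was integrated by code.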